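**Plan** (locants: the target is a tricyclo[5.4.0.0^{2,8}]undecane; cyclobutane = C1–C2–C8–C7; C9–C10–C11 bridges C8/C1; C3–C4–C5–C6 bridges C2/C7)

- Retrosynthesis: three angelates; C9–CH3 (cuprate on the Δ9-11-one); C11=O/Δ9 from a C10 ketone; O4/O5 from a C6-carboxyl→C4 γ-lactone plus hydride at C5; C6–CH3; C5–C6 (Dieckmann); then C2–CH3 and C7–CH2 are cut together and C2–C7 is re-bonded, giving a wing-bridged bicyclo[1.1.0]butane ester made from a cyclohexene.
- Forward: six-membered ring → bicyclobutane (C2–C7 as central bond) → two bridgehead substituents → key step opens C2–C7 to the cyclobutane of a bicyclo[3.1.1]heptane → Dieckmann closes the seven-membered ring → lactone → hydride → enone → methyl → esters.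
- Stereochemistry: C1, C2, C7, C8 follow from how the bicyclobutane opens. CH3 enters syn to the C9–C11 bridge, the resident chain turns anti, the enolate is alkylated anti, and C7–H is set by a ring-enforced decarboxylation. Everything is meso or racemic up to step 9.
- Absolute configuration enters twice under reagent control, because the two bridges lie on opposite faces of the cyclobutane and cannot relay to each other: C6 by a chiral phase-transfer catalyst (step 10), C9 versus C11 by a chiral lithium amide (step 12). C4/C5 are relayed from C6 through the lactone; C9 is set by the cage.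
- Enabling feature: the one-carbon bridges C2 and C7 of the bicyclo[3.1.1]heptane (C1, C8, C9–C11) are 1,3 on the cyclobutane, and each carries its chain (C3, C6) anti and a small group (CH3, H) syn to the C9–C11 bridge. That is the pattern left by nucleophile/electrophile addition across the central bond of a 2,4-bridged bicyclobutane.

Key step: step 5

Remarks: "syn/anti" refer to the three-carbon bridge (C2–C4 of the bicyclo[3.1.1]heptanes, C9–C11 of the tricycles). The catalyst antipode in step 10 and the amide antipode in step 12 are the ones that give the configurations drawn; both antipodes are available and the sense must be fixed by experiment.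

Step 1
Reactants: 1 1,4-dioxaspiro[4.5]dec-7-ene
Product: 2 7,7-dibromospiro[bicyclo[4.1.0]heptane-3,2'-[1,3]dioxolane] (racemic)
Conditions: CHBr3, KOt-Bu, pentane, −10 → 20 °C
Reagents that add atoms: bromoform BrC(Br)Br
Why: Dibromocarbene from α-elimination of bromoform should add to the only C=C bond in a cis [2+1] cycloaddition; the ketal is inert to base.

Step 2
Reactants: 2 dibromocyclopropane
Product: 4 spiro[1,3-dioxolane-2,4'-tricyclo[4.1.0.0^{2,7}]heptane], via bromolithio carbenoid 3 (not isolated)
Conditions: MeLi, Et2O, −78 → 0 °C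
Reagents that add atoms: none
Why: Br/Li exchange and α-elimination should give the cyclopropylidene, which inserts into the syn C–H of a ring CH2 next to the cyclopropane (carbenoid route to tricyclo[4.1.0.0^{2,7}]heptanes); the CH2 remote from the ketal carbon should be preferred because the other is neopentyl-like and deactivated by two β-oxygens, which puts the ketal in the middle of the bridge and makes 4 achiral.

Step 3
Reactants: 4 bicyclobutane ketal
Product: 6 1'-(3,3-dimethoxypropyl)spiro[1,3-dioxolane-2,4'-tricyclo[4.1.0.0^{2,7}]heptane], via bridgehead lithio compound 5 (not isolated)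
Conditions: n-BuLi, TMEDA, Et2O, 25 °C; then Br(CH2)2CH(OMe)2, −78 → 25 °C
Reagents that add atoms: 3-bromo-1,1-dimethoxypropane COC(CCBr)OC
Why: The s-rich bridgehead C–H of a bicyclobutane is metalated by n-BuLi/TMEDA and the two bridgeheads of 4 are equivalent, so SN2 alkylation with the primary bromide should give one product; the acetal chain tolerates organolithiums.

Step 4
Reactants: 6 alkylated bicyclobutane
Product: 8 benzyl 7'-(3,3-dimethoxypropyl)spiro[1,3-dioxolane-2,4'-tricyclo[4.1.0.0^{2,7}]heptane]-1'-carboxylate, via bridgehead lithio compound 7 (not isolated)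
Conditions: n-BuLi, TMEDA, Et2O, 25 °C; then cannulated into ClCO2Bn, THF, −78 °C
Reagents that add atoms: benzyl chloroformate O=C(Cl)OCc1ccccc1
Why: The remaining bridgehead C–H is lithiated in the same way and the organolithium is alkoxycarbonylated by inverse addition to the chloroformate; 8 keeps a mirror plane through both bridgeheads.

Step 5
Reactants: 8 bicyclobutane benzyl ester
Product: 10 benzyl 6-(2-tert-butoxy-2-oxoethyl)-7-(3,3-dimethoxypropyl)-7-methylspiro[bicyclo[3.1.1]heptane-3,2'-[1,3]dioxolane]-6-carboxylate (meso; both chains anti, CH3 and CO2Bn syn), via lithium ester enolate 9 (not isolated)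
Conditions: Me2CuLi (CuI, 2 MeLi), PBu3, Et2O–THF, −78 → −20 °C; then BrCH2CO2t-Bu, DMPU, −78 → 0 °C
Reagents that add atoms: lithium dimethylcuprate [Li+].C[Cu-]C; tert-butyl bromoacetate CC(C)(C)OC(=O)CBr
Why: The cuprate should attack the bridgehead β to the ester from the rear of the strained central C–C bond (homoconjugate addition), cleaving it and leaving ester enolate 9, which is then C-alkylated by the bromoacetate; the closest known reaction type is copper-mediated homoconjugate addition/enolate trapping of bicyclo[1.1.0]butane-1-carboxylates and -sulfones, including wing-bridged tricyclo[4.1.0.0^{2,7}]heptanes. No ring is closed: the tricycle becomes the bicyclo[3.1.1]heptane and two C–C bonds are made across the future cyclobutane. At C7 (future C2) rear-side entry places CH3 syn to the ketal bridge, so the resident dimethoxypropyl chain turns anti. At C6 (future C7) the planar enolate carbon lies under the three-carbon bridge, whose C3 screens the upper face, so the electrophile should enter from below and CH2CO2t-Bu ends anti with CO2Bn syn. Regiochemistry is fixed by the ester (attack only at the β-bridgehead); the acetal chain offers the enolate no internal electrophile and the benzyl ester is not attacked by the Gilman reagent at low temperature. The product is meso, so no control of absolute configuration is needed here.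

Step 6
Reactants: 10 acetal diester
Product: 11 benzyl 6-(2-tert-butoxy-2-oxoethyl)-7-(3-methoxy-3-oxopropyl)-7-methylspiro[bicyclo[3.1.1]heptane-3,2'-[1,3]dioxolane]-6-carboxylate (meso)
Conditions: O3, EtOAc, −78 °C; N2 purge
Reagents that add atoms: ozone [O-][O+]=O
Why: Ozone should oxidise the acetal C–H (insertion to a hydrotrioxide that collapses to ester, methanol and O2), turning the dimethyl acetal into the methyl ester; the ketal (no C–H), the esters and the saturated cage are untouched.

Step 7
Reactants: 11 triester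
Product: 12 7-benzyl 6-tert-butyl 2-methyl-5-oxospiro[tricyclo[5.4.0.0^{2,8}]undecane-10,2'-[1,3]dioxolane]-6,7-dicarboxylate (racemic, C6 epimers)
Conditions: KOt-Bu, THF, 0 → 25 °C; AcOH quench
Reagents that add atoms: none
Why: Dieckmann condensation: the only efficient pairing is the enolate of the tert-butyl acetate arm (C6) with the unhindered methyl ester (C5), since the tert-butyl ester is a poor electrophile and the benzyl ester sits on a quaternary bridge carbon; the two chains are held cis-1,3-diaxial on the cyclobutane, so the seven-membered ring should close and be driven by deprotonation of the β-keto ester.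

Step 8
Reactants: 12 benzyl ester
Product: 13 6-(tert-butoxycarbonyl)-2-methyl-5-oxospiro[tricyclo[5.4.0.0^{2,8}]undecane-10,2'-[1,3]dioxolane]-7-carboxylic acid
Conditions: H2 (1 atm), 10% Pd/C, EtOAc, 25 °C
Reagents that add atoms: none
Why: Hydrogenolysis of the benzyl ester, the only reducible group present, should unmask the C7 carboxylic acid.

Step 9
Reactants: 13 carboxylic acid
Product: 14 tert-butyl 2-methyl-5-oxospiro[tricyclo[5.4.0.0^{2,8}]undecane-10,2'-[1,3]dioxolane]-6-carboxylate (racemic, C6 epimers)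
Conditions: 9-mesityl-10-methylacridinium BF4 (5 mol%), (PhS)2 (10 mol%), i-Pr2NEt (20 mol%), CF3CH2OH, 450 nm, 25 °C
Reagents that add atoms: none
Why: Acridinium-photocatalysed hydrodecarboxylation (carboxylate oxidation, loss of CO2, H-atom transfer from thiophenol) should give the C7 radical, and because C6 is locked anti by the seven-membered ring the hydrogen can only be delivered syn to the bridge, so C7 is set by the ring and not by facial selectivity.

Step 10
Reactants: 14 β-keto ester
Product: 15 tert-butyl (6R)-2,6-dimethyl-5-oxospiro[tricyclo[5.4.0.0^{2,8}]undecane-10,2'-[1,3]dioxolane]-6-carboxylate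
Conditions: MeI, CsOH·H2O, C2-symmetric binaphthyl-derived spiro quaternary ammonium bromide (3,4,5-trifluorophenyl substituted, 1 mol%), toluene, −40 °C
Reagents that add atoms: iodomethane CI
Why: Asymmetric phase-transfer alkylation of a cyclic β-keto tert-butyl ester: both C6 epimers converge on one enolate, and since the cage of 14 is meso the chiral ammonium ion pair alone should decide the face of methylation, creating the quaternary C6 as the first absolute stereocentre.

Step 11
Reactants: 15 methylated β-keto ester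
Product: 19 keto-lactone ketone (γ-lactone from the C6 carboxyl to O–C4 of 4-hydroxy-2,6-dimethyl-5,10-dioxotricyclo[5.4.0.0^{2,8}]undecane-6-carboxylic acid), via potassium enolate 16 (not isolated), via 4-bromo ketone 17 (not isolated), via keto-lactone ketal 18 (not isolated)
Conditions: KHMDS, THF, −78 °C; NBS, −78 °C; then LiBr (cat.), DMF, 60 °C; then 1 M HCl, THF, 25 °C
Reagents that add atoms: water O
Why: Enolisation can only go toward C4 (C6 is quaternary); in bromide 17 the tert-butyl ester carbonyl oxygen should displace bromide intramolecularly (5-exo, loss of isobutene) only from the epimer with Br anti to the ester, while bromide exchange equilibrates the C4 epimers, so both funnel into the cis γ-lactone; aqueous acid then removes the dioxolane.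

Step 12
Reactants: 19 keto-lactone ketone
Product: 21 Δ9-enol triflate (10-trifluoromethanesulfonyloxy-9-ene of the keto-lactone), via lithium enolate 20 (not isolated)
Conditions: C2-symmetric lithium bis(1-phenylethyl)amide (from the amine and n-BuLi), LiCl, THF, −100 → −78 °C; then N-(5-chloropyridin-2-yl)triflimide, −78 °C
Reagents that add atoms: N-(5-chloropyridin-2-yl)-bis(trifluoromethanesulfonyl)imide O=S(=O)(N(c1ccc(Cl)cn1)S(=O)(=O)C(F)(F)F)C(F)(F)F
Why: Deprotonation of a locally Cs-symmetric bicyclic ketone by a chiral lithium amide (the lactone and C5 ketone carry no enolisable hydrogen), followed by O-triflation, should turn the C9 methylene into the vinyl carbon and so distinguish C9 from C11 relative to the fixed C6; the bottom of the molecule is too remote to bias the outcome.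

Step 13
Reactants: 21 enol triflate
Product: 22 Δ9 alkene of the keto-lactone
Conditions: Pd(OAc)2 (5 mol%), PPh3, n-Bu3N, HCO2H, DMF, 60 °C
Reagents that add atoms: none
Why: Palladium-catalysed formate reduction of an enol triflate should give the alkene without touching lactone or ketone.

Step 14
Reactants: 22 alkene
Product: 23 11-hydroxy-Δ9 keto-lactone (C11 epimers)
Conditions: SeO2 (0.5 equiv), t-BuOOH, CH2Cl2, 25 °C
Reagents that add atoms: selenium dioxide O=[Se]=O; tert-butyl hydroperoxide CC(C)(C)OO
Why: Selenium dioxide allylic oxidation (ene reaction then [2,3]-sigmatropic shift) passes through no symmetric allyl intermediate, and the only abstractable allylic hydrogen is on C11 (the other allylic position is the C8 bridgehead), so oxygen should go to C11 with the double bond kept at C9–C10; the C11 configuration is irrelevant.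

Step 15
Reactants: 23 allylic alcohol keto-lactone
Product: 24 (1R,2R,4S,5S,6S,7S,8S)-6-(hydroxymethyl)-2,6-dimethyltricyclo[5.4.0.0^{2,8}]undec-9-ene-4,5,11-triol (C11 epimers)
Conditions: LiAlH4, THF, −78 → 0 °C
Reagents that add atoms: none
Why: Hydride should attack the C5 ketone from the face of the two-atom lactone bridge, the other face being screened by the cage (C8–H), giving 5-OH trans to both O4 and the C6 carbinol carbon, and then reduce the lactone to the 4-OH and the primary alcohol.

Step 16
Reactants: 24 tetraol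
Product: 25 (1R,2R,4S,5S,6S,7S,8S)-4,5-dihydroxy-6-(hydroxymethyl)-2,6-dimethyltricyclo[5.4.0.0^{2,8}]undec-9-en-11-one
Conditions: MnO2, CH2Cl2, 25 °C
Reagents that add atoms: none
Why: Manganese dioxide should oxidise only the allylic C11 alcohol, giving the bicyclo[3.1.1]hept-3-en-2-one-type enone.

Step 17
Reactants: 25 enone triol
Product: 26 (1R,2R,4S,5S,6S,7S,8S,9R)-4,5-dihydroxy-6-(hydroxymethyl)-2,6,9-trimethyltricyclo[5.4.0.0^{2,8}]undecan-11-one
Conditions: Me2CuLi (CuI, 2 MeLi; 6 equiv), Et2O–THF, −78 → −40 °C; NH4Cl/NH3 quench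
Reagents that add atoms: lithium dimethylcuprate [Li+].C[Cu-]C
Why: Conjugate addition of the Gilman reagent to the enone (the excess covers the three hydroxyl groups) should occur on the face of the C7–H bridge, away from the syn methyl on C2, setting C9 as in cuprate additions to 6,6-dimethylbicyclo[3.1.1]hept-3-en-2-one.

Step 18
Reactants: 26 triol ketone
Product: 28 CNP0214984.1, [(1R,2R,4S,5S,6S,7S,8S,9R)-4,5-bis{[(2Z)-2-methylbut-2-enoyl]oxy}-2,6,9-trimethyl-11-oxotricyclo[5.4.0.0^{2,8}]undecan-6-yl]methyl (2Z)-2-methylbut-2-enoate, via trilithium alkoxide 27 (not isolated)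
Conditions: LiHMDS (3.1 equiv), THF, −78 °C; angelic anhydride, −78 → 0 °C
Reagents that add atoms: angelic anhydride C/C=C(/C)C(=O)OC(=O)/C(C)=C\C
Why: Acylation of lithium alkoxides with angelic anhydride at low temperature, without a nucleophilic amine catalyst, should give the three (Z)-esters without Z→E isomerisation; O–H deprotonation is faster than enolisation of the C11 ketone.

**Compound list**

1 | 1,4-dioxaspiro[4.5]dec-7-ene | C1=CCC2(CC1)OCCO2 | starting material
2 | 7,7-dibromospiro[bicyclo[4.1.0]heptane-3,2'-[1,3]dioxolane] (racemic) | BrC1(Br)[C@H]2CCC3(C[C@@H]12)OCCO3 | intermediate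
3 | 7-bromo-7-lithio carbenoid of 2 | [Li]C1(Br)[C@H]2CCC3(C[C@@H]12)OCCO3 | intermediate
4 | spiro[1,3-dioxolane-2,4'-tricyclo[4.1.0.0^{2,7}]heptane] (achiral) | C1COC2(O1)C[C@H]1[C@H]3[C@@H](C2)[C@@H]13 | intermediate
5 | 1'-lithio derivative of 4 | C1COC2(O1)C[C@H]1[C@H]3[C@@H](C2)[C@@]13[Li] | intermediate
6 | 1'-(3,3-dimethoxypropyl)spiro[1,3-dioxolane-2,4'-tricyclo[4.1.0.0^{2,7}]heptane] | C1COC2(O1)C[C@H]1[C@H]3[C@@H](C2)[C@@]13CCC(OC)OC | intermediate
7 | 7'-lithio derivative of 6 | C1COC2(O1)C[C@H]1[C@@]3([Li])[C@@H](C2)[C@@]13CCC(OC)OC | intermediate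
8 | benzyl 7'-(3,3-dimethoxypropyl)spiro[1,3-dioxolane-2,4'-tricyclo[4.1.0.0^{2,7}]heptane]-1'-carboxylate | C1COC2(O1)C[C@H]1[C@@]3(C(=O)OCc4ccccc4)[C@@H](C2)[C@@]13CCC(OC)OC | intermediate
9 | lithium enolate of the benzyl ester after methyl transfer (7-methyl, chain anti) | [Li+].[O-]C(OCc1ccccc1)=C1[C@@H]2CC3(OCCO3)C[C@H]1[C@]2(C)CCC(OC)OC | intermediate
10 | benzyl 6-(2-tert-butoxy-2-oxoethyl)-7-(3,3-dimethoxypropyl)-7-methylspiro[bicyclo[3.1.1]heptane-3,2'-[1,3]dioxolane]-6-carboxylate (meso; chains anti) | CC(C)(C)OC(=O)C[C@@]1(C(=O)OCc2ccccc2)[C@@H]3CC4(OCCO4)C[C@H]1[C@]3(C)CCC(OC)OC | intermediate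
11 | benzyl 6-(2-tert-butoxy-2-oxoethyl)-7-(3-methoxy-3-oxopropyl)-7-methylspiro[bicyclo[3.1.1]heptane-3,2'-[1,3]dioxolane]-6-carboxylate (meso) | CC(C)(C)OC(=O)C[C@@]1(C(=O)OCc2ccccc2)[C@@H]3CC4(OCCO4)C[C@H]1[C@]3(C)CCC(=O)OC | intermediate
12 | 7-benzyl 6-tert-butyl 2-methyl-5-oxospiro[tricyclo[5.4.0.0^{2,8}]undecane-10,2'-[1,3]dioxolane]-6,7-dicarboxylate (racemic, C6 epimers) | CC(C)(C)OC(=O)C1[C@@]2(C(=O)OCc3ccccc3)[C@@H]3CC4(OCCO4)C[C@H]2[C@]3(C)CCC1=O | intermediate
13 | 6-(tert-butoxycarbonyl)-2-methyl-5-oxospiro[tricyclo[5.4.0.0^{2,8}]undecane-10,2'-[1,3]dioxolane]-7-carboxylic acid | CC(C)(C)OC(=O)C1[C@@]2(C(=O)O)[C@@H]3CC4(OCCO4)C[C@H]2[C@]3(C)CCC1=O | intermediate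
14 | tert-butyl 2-methyl-5-oxospiro[tricyclo[5.4.0.0^{2,8}]undecane-10,2'-[1,3]dioxolane]-6-carboxylate (racemic, C6 epimers) | CC(C)(C)OC(=O)C1[C@H]2[C@@H]3CC4(OCCO4)C[C@H]2[C@]3(C)CCC1=O | intermediate
15 | tert-butyl (6R)-2,6-dimethyl-5-oxospiro[tricyclo[5.4.0.0^{2,8}]undecane-10,2'-[1,3]dioxolane]-6-carboxylate | CC(C)(C)OC(=O)[C@]1(C)[C@H]2[C@@H]3CC4(OCCO4)C[C@H]2[C@]3(C)CCC1=O | intermediate
16 | potassium C4-enolate of 15 | CC(C)(C)OC(=O)[C@]1(C)[C@H]2[C@@H]3CC4(OCCO4)C[C@H]2[C@]3(C)CC=C1[O-].[K+] | intermediate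
17 | 4-bromo derivative of 15 (C4 epimers) | CC(C)(C)OC(=O)[C@]1(C)[C@H]2[C@@H]3CC4(OCCO4)C[C@H]2[C@]3(C)CC(Br)C1=O | intermediate
18 | keto-lactone ketal (C6 carboxyl lactonised onto O–C4, 5-oxo, 10-dioxolane) | O=C1O[C@H]2C[C@@]3(C)[C@@H]4CC5(OCCO5)C[C@H]3[C@@H]4[C@]1(C)C2=O | intermediate
19 | keto-lactone ketone (5,10-dioxo) | O=C1O[C@H]2C[C@@]3(C)[C@@H]4CC(=O)C[C@H]3[C@@H]4[C@]1(C)C2=O | intermediate
20 | lithium Δ9-enolate of 19 | O=C1O[C@H]2C[C@@]3(C)[C@@H]4CC([O-])=C[C@H]3[C@@H]4[C@]1(C)C2=O.[Li+] | intermediate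
21 | Δ9-enol triflate of the keto-lactone | O=C1O[C@H]2C[C@@]3(C)[C@@H]4CC(OS(=O)(=O)C(F)(F)F)=C[C@H]3[C@@H]4[C@]1(C)C2=O | intermediate
22 | Δ9 alkene of the keto-lactone | O=C1O[C@H]2C[C@@]3(C)[C@@H]4CC=C[C@H]3[C@@H]4[C@]1(C)C2=O | intermediate
23 | 11-hydroxy-Δ9 keto-lactone (C11 epimers) | O=C1O[C@H]2C[C@@]3(C)[C@@H]4C(O)C=C[C@H]3[C@@H]4[C@]1(C)C2=O | intermediate
24 | (1R,2R,4S,5S,6S,7S,8S)-6-(hydroxymethyl)-2,6-dimethyltricyclo[5.4.0.0^{2,8}]undec-9-ene-4,5,11-triol (C11 epimers) | OC[C@]1(C)[C@H]2[C@@H]3C=CC(O)[C@H]2[C@]3(C)C[C@H](O)[C@H]1O | intermediate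
25 | (1R,2R,4S,5S,6S,7S,8S)-4,5-dihydroxy-6-(hydroxymethyl)-2,6-dimethyltricyclo[5.4.0.0^{2,8}]undec-9-en-11-one | OC[C@]1(C)[C@H]2[C@@H]3C=CC(=O)[C@H]2[C@]3(C)C[C@H](O)[C@H]1O | intermediate
26 | (1R,2R,4S,5S,6S,7S,8S,9R)-4,5-dihydroxy-6-(hydroxymethyl)-2,6,9-trimethyltricyclo[5.4.0.0^{2,8}]undecan-11-one | OC[C@]1(C)[C@H]2[C@@H]3[C@H](C)CC(=O)[C@H]2[C@]3(C)C[C@H](O)[C@H]1O | intermediate
27 | trilithium alkoxide of 26 | [Li+].[Li+].[Li+].[O-]C[C@]1(C)[C@H]2[C@@H]3[C@H](C)CC(=O)[C@H]2[C@]3(C)C[C@H]([O-])[C@H]1[O-] | intermediate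
28 | CNP0214984.1, tris-angelate of 26 | C/C=C(/C)C(=O)OC[C@]1(C)[C@H]2[C@@H]3[C@H](C)CC(=O)[C@H]2[C@]3(C)C[C@H](OC(=O)/C(C)=C\C)[C@H]1OC(=O)/C(C)=C\C | target

**Totals:** 18 steps; longest linear sequence 18 steps.

**Steps most likely to fail**

Step 5 (key step). Risk: C-alkylation of the crowded enolate 9 may be outrun by proton transfer from the enolisable bromoacetate, so that only the protonated ester results. The fallback sets out from 8 and returns at 10. The same cuprate addition would be quenched with allyl bromide, the most reactive class of electrophile for such enolates, to give benzyl 6-allyl-7-(3,3-dimethoxypropyl)-7-methylspiro[bicyclo[3.1.1]heptane-3,2'-[1,3]dioxolane]-6-carboxylate F1. Lemieux–Johnson cleavage (OsO4 cat., NaIO4, 2,6-lutidine) would give the aldehyde F2 and Pinnick oxidation the acid F3. tert-Butyl ester formation (Boc2O, DMAP, t-BuOH) would then give 10.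

Step 12. Risk: the chiral amide may discriminate poorly between the diastereotopic α-methylenes, or the enolate may equilibrate before O-triflation. The fallback sets out from 19 and returns at 23. Proline-catalysed α-aminoxylation with nitrosobenzene would place oxygen directly on C11 to give the anilinooxy ketone F4, which Zn/AcOH would cleave to the α-hydroxy ketone F5. Silylation (TBSOTf, 2,6-lutidine) would give F6. Enolisation toward C9 (KHMDS, PhNTf2) would give enol triflate F7 and Pd/formate reduction the allylic silyl ether F8. HF·pyridine would release 23. This removes both the lithium amide and the selenium step.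

Step 10. Risk: an uncatalysed background alkylation, or poor face discrimination by the ion pair at the hindered C6, would erode the enantiomeric purity on which all later diastereoselectivity rests. The fallback sets out from 14 and returns at 15. Noyori hydrogenation with dynamic kinetic resolution (Ru–BINAP, H2) would give the enantioenriched β-hydroxy ester F9. Fráter–Seebach alkylation (2 LDA, MeI; methyl anti to the alkoxide) would give F10. Dess–Martin oxidation would then give 15.

**Further compounds**

F1 | step 5 | benzyl 6-allyl-7-(3,3-dimethoxypropyl)-7-methylspiro[bicyclo[3.1.1]heptane-3,2'-[1,3]dioxolane]-6-carboxylate | C=CC[C@@]1(C(=O)OCc2ccccc2)[C@@H]3CC4(OCCO4)C[C@H]1[C@]3(C)CCC(OC)OC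
F2 | step 5 | 6-(2-oxoethyl) analogue of F1 | O=CC[C@@]1(C(=O)OCc2ccccc2)[C@@H]3CC4(OCCO4)C[C@H]1[C@]3(C)CCC(OC)OC
F3 | step 5 | 6-(carboxymethyl) analogue of F1 | OC(=O)C[C@@]1(C(=O)OCc2ccccc2)[C@@H]3CC4(OCCO4)C[C@H]1[C@]3(C)CCC(OC)OC
F4 | step 12 | 11-(anilinooxy) derivative of 19 | O=C1O[C@H]2C[C@@]3(C)[C@@H]4C(ONc5ccccc5)C(=O)C[C@H]3[C@@H]4[C@]1(C)C2=O
F5 | step 12 | 11-hydroxy derivative of 19 | O=C1O[C@H]2C[C@@]3(C)[C@@H]4C(O)C(=O)C[C@H]3[C@@H]4[C@]1(C)C2=O
F6 | step 12 | 11-(tert-butyldimethylsilyloxy) derivative of 19 | O=C1O[C@H]2C[C@@]3(C)[C@@H]4C(O[Si](C)(C)C(C)(C)C)C(=O)C[C@H]3[C@@H]4[C@]1(C)C2=O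
F7 | step 12 | 11-silyloxy Δ9-enol triflate | O=C1O[C@H]2C[C@@]3(C)[C@@H]4C(O[Si](C)(C)C(C)(C)C)C(OS(=O)(=O)C(F)(F)F)=C[C@H]3[C@@H]4[C@]1(C)C2=O
F8 | step 12 | 11-silyloxy Δ9 alkene (TBS ether of 23) | O=C1O[C@H]2C[C@@]3(C)[C@@H]4C(O[Si](C)(C)C(C)(C)C)C=C[C@H]3[C@@H]4[C@]1(C)C2=O
F9 | step 10 | tert-butyl 5-hydroxy-2-methylspiro[tricyclo[5.4.0.0^{2,8}]undecane-10,2'-[1,3]dioxolane]-6-carboxylate (trans) | CC(C)(C)OC(=O)[C@H]1[C@H]2[C@@H]3CC4(OCCO4)C[C@H]2[C@]3(C)CC[C@@H]1O
F10 | step 10 | tert-butyl 5-hydroxy-2,6-dimethylspiro[tricyclo[5.4.0.0^{2,8}]undecane-10,2'-[1,3]dioxolane]-6-carboxylate | CC(C)(C)OC(=O)[C@]1(C)[C@H]2[C@@H]3CC4(OCCO4)C[C@H]2[C@]3(C)CC[C@@H]1O
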